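**Next flask.** The midnight run and the noon run have to choose one recipe for the next flask, the one with the most target at the end.

| setting | midnight | noon | beta | eta | zeta | gamma |
|---|---|---|---|---|---|---|
| starting material | 0.10 M | 0.10 M | 0.10 M | 0.10 M | 0.10 M | 0.10 M |
| coupling partner | 0.15 M | 0.60 M | 0.300 M | 0.300 M | 0.300 M | 0.300 M |
| temperature | 82 °C | 110 °C | 95 °C | 70 °C |  | 120 °C |
| remark | run made earlier | run made earlier |  |  | at 70 °C until 2.5 h, from then on at 120 °C |  |
| time |  |  | 12 h | 12 h | 12 h | 12 h |

- midnight (time / h: target / %, starting material / %): 8.00: 7.8, 1.0; 15.0: 15.9, 1.4; 20.0: 17.9, 1.3; 30.0: 23.0, 0.8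
- noon (time / h: target / %, starting material / %): 0.500: 10.3, 0; 1.33: 20.3, 0; 3.00: 22.7, 0; 8.00: 16.0, 0

(each reading ± 1 percentage point)

- which flask leads in amount of target, in percent of the starting material charged ("all alike" within 1.5 percentage points) (beta / eta / zeta / gamma / all alike)
- how much target is there at the end, in percent of the starting material charged: beta
- how much target is there at the end, in percent of the starting material charged: eta
- how much target is there at the end, in percent of the starting material charged: zeta
- how much target is there at the end, in percent of the starting material charged: gamma

- the earlier runs were read with a standard deviation of 1 percentage point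

**One clock.** At midnight the first reading shows starting material at 1.0% and target at 7.8%. So target rises after the starting material has fallen to that reading, and this reckoning takes the rise as independent of c(coupling partner). The first readings then compare temperature. Noon climbs 21.1 times as fast as midnight, which reads as an apparent activation energy of 123 kJ mol⁻¹. From 110 °C to 120 °C this gives 2.68, the clock factor (a shift factor): the noon hours that pass in one hour of a flask at 120 °C. Each flask is then read on the noon curve, whose fade after its highest reading is 0.0700 h⁻¹.

**The recipes.** Beta reaches 2.48 h of noon time, between the readings at 1.33 h and 3.00 h, so it should hold 20.3% to 22.7%. Eta reaches 0.132 h, and the first noon slope gives it 2.72%. Gamma passes 32.1 h of noon time, and the fade leaves 2.96%. Zeta, counted from its change of temperature, keeps 4.73%. So beta is charged, and gamma and zeta are left aside.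

**The forecast.** The forecast also chooses beta. It gives 23% for beta, 7.5% for eta, 11.5% for zeta and 9% for gamma. Its temperature scale differs from the one above: “Assuming first order in partner, Ea is about 85 kJ/mol.”

**The result.** Beta leads with 24.0%. Eta holds 4.13%, zeta 2.25% and gamma 1.14%.

    intermediate ⇌ target (K = 14.0, k = 6.60 × 10⁻⁵ min⁻¹, Ea = 114 kJ mol⁻¹, ΔH = −50.0 kJ mol⁻¹)
    starting material + coupling partner → intermediate (k = 0.0980 L mol⁻¹ min⁻¹, Ea = 64.0 kJ mol⁻¹)
    intermediate → side product (k = 1.70 × 10⁻⁴ min⁻¹, Ea = 112 kJ mol⁻¹)
    (constants at 70 °C)

**Gamma's fade.** Gamma's target falls from 6.05% at 6.00 h to 1.14% at 12.0 h. That is a fade of 0.278 h⁻¹, while the clock factor on the noon fade gives 0.187 h⁻¹. The main reason for gamma's low target at the end is the step from intermediate to side product: without that step, gamma holds 60.1%.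

**A shorter gamma.** A gamma flask stopped at 3.0 h has run 8.03 h of noon time, which matches the time of the last noon reading, so the clock expects that reading, 16.0%. The computed flask holds 13.9%.

(The numbers in the tables are calculated with made-up constants; noise was put on by code.)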